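## Analysis of the target

Perlatolic acid (12) is a para-depside: two benzene rings joined by one aryl ester, with no stereocenters. Ring A is the acyl half, carrying the ester carbonyl at C1, a free hydroxyl at C2, a methoxy group at C4 and a pentyl chain at C6. Ring B is olivetolic acid (carboxyl at C1, hydroxyl at C2, pentyl at C6) acylated on the oxygen at C4. The sensitive groups are the depside ester (an activated aryl ester that nucleophiles and strong base cleave), the β-resorcylic acid of ring B (prone to decarboxylation on heating or in strong acid) and the two carbonyl-chelated phenols. The difficulty lies in telling oxygens apart, not in the skeleton: the ester must form at O4 and not O2 of ring B, ring A must end with O2 free and O4 methylated, and the acid must be freed last. The ester carbonyl is also flanked on ring A by two ortho substituents (the C2 oxygen and the C6 pentyl group), which slows reactions of an ordinary activated acid derivative. The strategy rests on the carbonyl carbon between C1 of ring A and O4 of ring B: it is a single carbon at the oxidation level of carbon monoxide, so it can be brought in as CO onto an aryl iodide at C1 of ring A. That iodide position lies next to the pentyl group, ortho to one oxygen and para to the other, so it can be reached from a symmetric dimethyl ether in which both positions beside the pentyl group are identical.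

## Retrosynthetic reasoning

12 to 11. The carboxylic acid of 12 is traced back to its benzyl ester 11 by cutting the O–benzyl bond. The free acid is the group most easily lost and would interfere with basic and metal-mediated steps, so it stays covered to the end. The forward step is a neutral hydrogenolysis that leaves the depside ester, the aryl methyl ether and both phenols alone.

11 to 9. The free hydroxyl at C2 of ring A is traced back to a methyl ether, so the forward step cuts the O–CH3 bond at O2. This mask makes the two oxygens of ring A identical before the coupling, which is what makes the ring A piece symmetric and cheap. The forward step must then distinguish two methyl ethers. Only the O2 ether sits beside the depside carbonyl and can be held with it in a six-membered chelate by a boron Lewis acid (boron-bound species 10); the O4 ether cannot.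

9 to 2, 8 and 7. This is the central disconnection. Two bonds at the depside carbonyl carbon are cut: the bond to C1 of ring A and the bond to O4 of ring B. Every other bond of 9 lies in an aromatic ring or a simple side chain that is available intact, so cutting on both sides of this carbon gives the most convergent split. It also turns the ring A piece from a hindered acid, which would need its own synthesis and activation, into the aryl iodide 2, with carbon monoxide 8 as the one-carbon piece. The forward reaction is a palladium-catalysed three-component ester synthesis. It must acylate O4 and not O2 of 7, and it must give the ester and not the diaryl ether.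

2 to 1. The C–I bond is cut. In 1 the two positions beside the pentyl group are equivalent, each para to one methoxy group and ortho to the other. The third free position lies between the two methoxy groups and is only ortho-activated and more shielded. Electrophilic iodination should therefore lead to 2.

7 to 6. The benzyl ester is cut at its O–CH2 bond. The forward step alkylates the carboxylate of 6 under conditions too weakly basic to touch the phenols.

6 to 5 to 3. The bond between C1 of ring B and the carboxyl carbon is cut. The carbon is introduced at the aldehyde level (5, through iminium salt 4) and then oxidised. Direct carboxylation of a 5-alkylresorcinol can also attack the position between the two hydroxyls. Formylation of 3 is expected to go beside the chain, para to one hydroxyl and ortho to the other, which is the pattern ring B needs.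

## Alternatives that were turned down

Alternative 1: Ring A is opened across its C1–C6 bond, so it becomes a linear tetracarbonyl chain already attached to O4 of ring B: benzyl 2-hydroxy-6-pentyl-4-[(3,5,7-trioxododecanoyl)oxy]benzoate (A2).
- Forward key step: an intramolecular aldol of the C2 methylene onto the C7 ketone, followed by dehydration and enolisation, gives benzyl 4-[(2,4-dihydroxy-6-pentylbenzoyl)oxy]-2-hydroxy-6-pentylbenzoate (A1).
- For: it follows the biosynthetic logic of resorcylate rings. The chain dictates the substitution pattern of ring A. The depside ester exists before ring A does, so no hindered acylation, metal, CO or ether cleavage is needed.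
- Against: A2 is an aryl ester of a β-keto acid with an acidic phenol as leaving group. Its enolates can close onto the ester carbonyl instead (Claisen-type C-acylation or lactonisation to a hydroxypyrone) and expel ring B, destroying the bond the plan depends on. A2 needs a masked triketo acid that takes several steps to make. A1 still needs a selective methylation at O4 of ring A.
- Comparison: on built-in regiochemistry of ring A this alternative is stronger. The chosen route offers instead two stable aromatic partners, a shorter sequence and a bond-forming step that cannot fragment the depside.

Alternative 2: Ring B is cut at its C1–C6 and C2–C3 bonds. This leads back to the pyranone 2-oxo-6-pentyl-2H-pyran-4-yl 2-(benzyloxy)-4-methoxy-6-pentylbenzoate (A4) and the silyl ketene acetal benzyl 3-(benzyloxy)-3-[(trimethylsilyl)oxy]prop-2-enoate (A5).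
- Forward key step: a [4+2] addition of A5 across C3 and C6 of A4, then extrusion of the lactone bridge and loss of one benzyloxy group, gives benzyl 4-{[2-(benzyloxy)-4-methoxy-6-pentylbenzoyl]oxy}-2-hydroxy-6-pentylbenzoate (A3).
- For: the pyranone fixes the pattern of ring B, so no choice between two hydroxyls arises. A3 needs only one hydrogenolysis to reach the target, which is a better end game than the chosen route.
- Against: A4 is a vinylogous mixed anhydride, and the nucleophilic carbon of A5 can attack the aroyl group or C4 instead of cycloadding. Pyranones are reluctant dienes. The ring A acid with its ortho benzyl ether must be made in several regiocontrolled steps and still has to be esterified as a hindered acid.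
- Comparison: this alternative is longer and keeps the problem that the CO route removes. In exchange for its cleaner end game, the chosen route offers a cheap symmetric ring A piece and a more reliable coupling.

Alternative 3: Ring A is cut at its C1–C2 and C5–C6 bonds. This leads back to the ynoate benzyl 2-hydroxy-4-(oct-2-ynoyloxy)-6-pentylbenzoate (A7) and 1,3-dimethoxy-1-[(trimethylsilyl)oxy]buta-1,3-diene (A8).
- Forward key step: a Diels–Alder addition in which the nucleophilic CH2 terminus of A8 bonds to the pentyl-bearing alkyne carbon of A7. Loss of the alkoxy group from the adduct then gives benzyl 2-hydroxy-4-[(2-hydroxy-4-methoxy-6-pentylbenzoyl)oxy]-6-pentylbenzoate (A6), benzyl perlatolate. The structure of A6 is that of 11, so from A6 only the final hydrogenolysis would remain.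
- For: ring A of A6 appears with O2 free and O4 methylated, so no ether cleavage is needed. The ester is made from an unhindered ynoic acid. The overall length is about the same as the chosen route. On protecting-group economy this alternative is stronger.
- Against: a β-alkyl ynoate is a sluggish dienophile and needs heat. A8 is a thermally and protically fragile silyl ketene acetal that the chelated phenol of A7 can desilylate. The aryl ynoate is itself an activated ester and a conjugate acceptor, open to acyl transfer and addition before A6 can form.
- Comparison: the chosen route offers a key step whose partners (an aryl iodide, a phenol and CO) are stable under the reaction conditions, and whose selectivity is set by hydrogen bonding in the substrate.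

Key step: step 5

Remark on the chemistry: the counter-ion of iminium intermediate 4 is written as chloride; dichlorophosphate may take its place without effect on the hydrolysis.

## Route

Step 1
Reactants: 1 1,3-dimethoxy-5-pentylbenzene
Product: 2 2-iodo-1,5-dimethoxy-3-pentylbenzene
Conditions: NIS (1.05 equiv), cat. CF3CO2H, MeCN, 0 °C to rt, dark
Reagents that add atoms: N-iodosuccinimide, O=C1CCC(=O)N1I
Why: Electrophilic aromatic iodination; the two positions beside the pentyl group are equivalent and each is para to one methoxy group, while the position between the methoxy groups is only ortho-activated and more shielded, so one equivalent of NIS should give mainly the mono-iodide 2.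

Step 2
Reactants: 3 olivetol (5-pentylbenzene-1,3-diol)
Product: 5 2,4-dihydroxy-6-pentylbenzaldehyde, via aryl iminium chloride 4 (not isolated)
Conditions: POCl3, DMF, 0 °C to rt; then ice-water, 50 °C
Reagents that add atoms: N,N-dimethylformamide, CN(C)C=O; water, O
Why: Vilsmeier–Haack formylation; the chloroiminium electrophile should attack the resorcinol beside the chain, para to one hydroxyl and ortho to the other, as is usual for 5-alkylresorcinols, and aqueous hydrolysis of iminium salt 4 releases the aldehyde.

Step 3
Reactants: 5 2,4-dihydroxy-6-pentylbenzaldehyde
Product: 6 2,4-dihydroxy-6-pentylbenzoic acid (olivetolic acid)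
Conditions: NaClO2, NaH2PO4, DMSO/H2O, 0 °C to rt
Reagents that add atoms: sodium chlorite, [Na+].[O-]Cl=O
Why: Pinnick (chlorite) oxidation of the aldehyde to the acid; DMSO consumes the hypochlorous acid formed so that the electron-rich ring is not chlorinated, and the low temperature avoids decarboxylation of the β-resorcylic acid.

Step 4
Reactants: 6 2,4-dihydroxy-6-pentylbenzoic acid
Product: 7 benzyl 2,4-dihydroxy-6-pentylbenzoate (benzyl olivetolate)
Conditions: BnBr (1.05 equiv), KHCO3, DMF, rt
Reagents that add atoms: benzyl bromide, BrCc1ccccc1
Why: SN2 O-alkylation of the carboxylate; bicarbonate deprotonates only the carboxylic acid, so both phenols should stay free.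

Step 5
Reactants: 2 2-iodo-1,5-dimethoxy-3-pentylbenzene; 7 benzyl 2,4-dihydroxy-6-pentylbenzoate; 8 carbon monoxide
Product: 9 benzyl 4-[(2,4-dimethoxy-6-pentylbenzoyl)oxy]-2-hydroxy-6-pentylbenzoate
Conditions: Pd(OAc)2 (5 mol %), Xantphos (6 mol %), CO (3 bar), Et3N, toluene, 90 °C
Reagents that add atoms: none
Why: This is a palladium-catalysed aryloxycarbonylation, the known carbonylative esterification of aryl halides with phenols. Zerovalent palladium formed from Pd(OAc)2 and Xantphos adds oxidatively to the C–I bond of 2; the resulting arylpalladium iodide, a divalent palladium species, binds 8, and migratory insertion gives the 2,4-dimethoxy-6-pentylbenzoyl palladium complex. Et3N deprotonates 7 at its more acidic 4-hydroxyl, the phenoxide replaces iodide on palladium, and C–O reductive elimination releases 9 and regenerates zerovalent palladium. No ring is closed and no stereocenter is formed. The step needs site selectivity between the two hydroxyls of 7: the 2-hydroxyl is tied up in a hydrogen bond to the benzyl ester carbonyl and is flanked by it, whereas the 4-hydroxyl is para to the ester, more acidic and flanked only by hydrogens. It also needs the ester and not the diaryl ether: under CO pressure, insertion into the crowded aryl–palladium bond should outrun direct C–O coupling, which this ligand promotes poorly. The two ortho substituents, which would slow attack on a free acyl derivative, matter less here because the acyl group and the phenoxide meet in the coordination sphere of the metal, and the wide bite angle of Xantphos favours the final reductive elimination.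

Step 6
Reactants: 9 benzyl 4-[(2,4-dimethoxy-6-pentylbenzoyl)oxy]-2-hydroxy-6-pentylbenzoate
Product: 11 benzyl 2-hydroxy-4-[(2-hydroxy-4-methoxy-6-pentylbenzoyl)oxy]-6-pentylbenzoate (benzyl perlatolate), via bis-dichloroboryl chelate 10 (not isolated)
Conditions: BCl3 (1 M in CH2Cl2, ca. 3 equiv), CH2Cl2, −78 °C to −10 °C; then cold H2O
Reagents that add atoms: none
Why: Chelation-controlled Lewis-acid cleavage of an aryl methyl ether; BCl3 bridges the depside carbonyl oxygen and the ortho methoxy oxygen of ring A in a six-membered chelate and chloride removes the methyl group by SN2, while the para methoxy group cannot chelate and should survive at low temperature. The ring B phenol is converted in passing into its dichloroboryl ether, and both B–O bonds of 10 hydrolyse on work-up.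

Step 7
Reactants: 11 benzyl 2-hydroxy-4-[(2-hydroxy-4-methoxy-6-pentylbenzoyl)oxy]-6-pentylbenzoate
Product: 12 perlatolic acid (2-hydroxy-4-[(2-hydroxy-4-methoxy-6-pentylbenzoyl)oxy]-6-pentylbenzoic acid)
Conditions: H2 (1 atm), 10% Pd/C, EtOAc, rt
Reagents that add atoms: none
Why: Catalytic hydrogenolysis of the benzyl ester; the conditions are neutral and at room temperature, so the depside ester, the aryl methyl ether and the decarboxylation-prone acid should be unaffected.

## Compound list

1 | 1,3-dimethoxy-5-pentylbenzene | CCCCCc1cc(OC)cc(OC)c1 | starting material
2 | 2-iodo-1,5-dimethoxy-3-pentylbenzene | CCCCCc1cc(OC)cc(OC)c1I | intermediate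
3 | olivetol (5-pentylbenzene-1,3-diol) | CCCCCc1cc(O)cc(O)c1 | starting material
4 | N-[(2,4-dihydroxy-6-pentylphenyl)methylidene]-N-methylmethanaminium chloride | CCCCCc1cc(O)cc(O)c1C=[N+](C)C.[Cl-] | intermediate
5 | 2,4-dihydroxy-6-pentylbenzaldehyde | CCCCCc1cc(O)cc(O)c1C=O | intermediate
6 | 2,4-dihydroxy-6-pentylbenzoic acid (olivetolic acid) | CCCCCc1cc(O)cc(O)c1C(=O)O | intermediate
7 | benzyl 2,4-dihydroxy-6-pentylbenzoate (benzyl olivetolate) | CCCCCc1cc(O)cc(O)c1C(=O)OCc1ccccc1 | intermediate
8 | carbon monoxide | [C-]#[O+] | starting material
9 | benzyl 4-[(2,4-dimethoxy-6-pentylbenzoyl)oxy]-2-hydroxy-6-pentylbenzoate | CCCCCc1cc(OC(=O)c2c(OC)cc(OC)cc2CCCCC)cc(O)c1C(=O)OCc1ccccc1 | intermediate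
10 | benzyl 2-[(dichloroboranyl)oxy]-4-({2-[(dichloroboranyl)oxy]-4-methoxy-6-pentylbenzoyl}oxy)-6-pentylbenzoate | CCCCCc1cc(OC(=O)c2c(OB(Cl)Cl)cc(OC)cc2CCCCC)cc(OB(Cl)Cl)c1C(=O)OCc1ccccc1 | intermediate
11 | benzyl 2-hydroxy-4-[(2-hydroxy-4-methoxy-6-pentylbenzoyl)oxy]-6-pentylbenzoate (benzyl perlatolate) | CCCCCc1cc(OC(=O)c2c(O)cc(OC)cc2CCCCC)cc(O)c1C(=O)OCc1ccccc1 | intermediate
12 | perlatolic acid | CCCCCc1cc(OC(=O)c2c(O)cc(OC)cc2CCCCC)cc(O)c1C(=O)O | target

## Step count and least certain steps

Total step count: 7. Longest linear sequence: 6 (steps 2, 3, 4, 5, 6, 7 from olivetol 3); step 1 is a one-step branch.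

Step 5 (key step). The most likely failure is slow capture of the crowded aroylpalladium intermediate by the weakly nucleophilic, electron-poor phenoxide. Reductive loss of iodine from 2 or deactivation of the catalyst under CO would then take over. The fallback sets out from 2 and comes back at 9, making the carbonyl carbon from carbon dioxide and activating the acid as an acylium precursor. Iodine–lithium exchange on 2 (n-BuLi, THF, −78 °C) should give (2,4-dimethoxy-6-pentylphenyl)lithium F1. Quenching with CO2 and acidification should give 2,4-dimethoxy-6-pentylbenzoic acid F2. Trifluoroacetic anhydride in toluene should convert F2 into 2,4-dimethoxy-6-pentylbenzoic trifluoroacetic anhydride F3, which ionises readily because the ring is electron-rich. Addition of 7 should then acylate its free 4-hydroxyl to give 9.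

Step 6. The most likely failure is loss of discrimination under the Lewis acid: cleavage of the para methyl ether as well, or attack on the depside ester. Early loss of the benzyl ester would be harmless, since it leads to 12 itself. The fallback sets out from 3 and comes back at 11, replacing the selective demethylation by a selective methylation. Olivetol 3 with MOMCl and i-Pr2NEt should give 1,3-bis(methoxymethoxy)-5-pentylbenzene F4. NIS in MeCN without acid should then iodinate beside the chain and give 2-iodo-1,5-bis(methoxymethoxy)-3-pentylbenzene F5. Carbonylative coupling of F5 with 7 and 8 under the conditions of step 5 should give benzyl 4-{[2,4-bis(methoxymethoxy)-6-pentylbenzoyl]oxy}-2-hydroxy-6-pentylbenzoate F6. Dilute HCl in MeOH at room temperature should remove both acetals to give benzyl 4-[(2,4-dihydroxy-6-pentylbenzoyl)oxy]-2-hydroxy-6-pentylbenzoate F7, which has the same structure as A1. One equivalent of TMSCHN2 in toluene/MeOH should methylate the only hydroxyl of F7 that is not hydrogen-bonded to a carbonyl, the one at C4 of ring A, and so give 11.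

Step 3. The most likely failure is chlorination of the electron-rich ring by hypochlorous acid that escapes the scavenger, or decarboxylation of the product during acidic work-up. The fallback sets out from 3 and comes back at 6 without passing through the aldehyde. Heating 3 with methoxymagnesium methyl carbonate, MeOMgOCO2Me, in DMF at about 120 °C and then acidifying in the cold should carboxylate ortho to a hydroxyl through a magnesium chelate and give 6. The regioisomeric acid from attack between the two hydroxyls may then have to be removed by crystallisation. This fallback makes no new compound.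

## Further compounds

F1 | step 5 | (2,4-dimethoxy-6-pentylphenyl)lithium | CCCCCc1cc(OC)cc(OC)c1[Li]
F2 | step 5 | 2,4-dimethoxy-6-pentylbenzoic acid | CCCCCc1cc(OC)cc(OC)c1C(=O)O
F3 | step 5 | 2,4-dimethoxy-6-pentylbenzoic trifluoroacetic anhydride | CCCCCc1cc(OC)cc(OC)c1C(=O)OC(=O)C(F)(F)F
F4 | step 6 | 1,3-bis(methoxymethoxy)-5-pentylbenzene | CCCCCc1cc(OCOC)cc(OCOC)c1
F5 | step 6 | 2-iodo-1,5-bis(methoxymethoxy)-3-pentylbenzene | CCCCCc1cc(OCOC)cc(OCOC)c1I
F6 | step 6 | benzyl 4-{[2,4-bis(methoxymethoxy)-6-pentylbenzoyl]oxy}-2-hydroxy-6-pentylbenzoate | CCCCCc1cc(OC(=O)c2c(OCOC)cc(OCOC)cc2CCCCC)cc(O)c1C(=O)OCc1ccccc1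
F7 | step 6 | benzyl 4-[(2,4-dihydroxy-6-pentylbenzoyl)oxy]-2-hydroxy-6-pentylbenzoate | CCCCCc1cc(OC(=O)c2c(O)cc(O)cc2CCCCC)cc(O)c1C(=O)OCc1ccccc1
F0 | step 3 | none | none
A1 | alternative 1 | benzyl 4-[(2,4-dihydroxy-6-pentylbenzoyl)oxy]-2-hydroxy-6-pentylbenzoate | CCCCCc1cc(O)cc(O)c1C(=O)Oc1cc(CCCCC)c(C(=O)OCc2ccccc2)c(O)c1
A2 | alternative 1 | benzyl 2-hydroxy-6-pentyl-4-[(3,5,7-trioxododecanoyl)oxy]benzoate | CCCCCC(=O)CC(=O)CC(=O)CC(=O)Oc1cc(CCCCC)c(C(=O)OCc2ccccc2)c(O)c1
A3 | alternative 2 | benzyl 4-{[2-(benzyloxy)-4-methoxy-6-pentylbenzoyl]oxy}-2-hydroxy-6-pentylbenzoate | CCCCCc1cc(OC(=O)c2c(OCc3ccccc3)cc(OC)cc2CCCCC)cc(O)c1C(=O)OCc1ccccc1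
A4 | alternative 2 | 2-oxo-6-pentyl-2H-pyran-4-yl 2-(benzyloxy)-4-methoxy-6-pentylbenzoate | CCCCCc1cc(OC(=O)c2c(OCc3ccccc3)cc(OC)cc2CCCCC)cc(=O)o1
A5 | alternative 2 | benzyl 3-(benzyloxy)-3-[(trimethylsilyl)oxy]prop-2-enoate (double-bond geometry not defined) | C[Si](C)(C)OC(OCc1ccccc1)=CC(=O)OCc1ccccc1
A6 | alternative 3 | benzyl 2-hydroxy-4-[(2-hydroxy-4-methoxy-6-pentylbenzoyl)oxy]-6-pentylbenzoate (benzyl perlatolate, same as 11) | CCCCCc1cc(OC(=O)c2c(O)cc(OC)cc2CCCCC)cc(O)c1C(=O)OCc1ccccc1
A7 | alternative 3 | benzyl 2-hydroxy-4-(oct-2-ynoyloxy)-6-pentylbenzoate | CCCCCC#CC(=O)Oc1cc(CCCCC)c(C(=O)OCc2ccccc2)c(O)c1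
A8 | alternative 3 | 1,3-dimethoxy-1-[(trimethylsilyl)oxy]buta-1,3-diene (geometry at C1=C2 not defined) | COC(=C)C=C(OC)O[Si](C)(C)C
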